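- At the last reading, 15.0 min, the north run (this very flask, followed so far) holds Q at 16.9 %. We want Q at 50 min, so we reckon only the correction still to come.

- north: Z 35 mM; J 2 equiv; the very flask that is asked about, followed so far
- flask: Z 35 mM; J 2.00 equiv; time 50 min

north run (percent of the Z charged)

| time / min | Q / % | X / % |
|---|---|---|
| 1.33 | 2.0 | 51.4 |
| 2.00 | 4.3 | 56.4 |
| 3.00 | 6.7 | 58.0 |
| 4.00 | 8.7 | 57.0 |
| 6.00 | 12.2 | 53.5 |
| 10.0 | 15.6 | 49.0 |
| 15.0 | 16.9 | 46.2 |

(each reading ± 0.3 percentage points)

- equivalents of J to Z, everything else as given, that leave most Q at 50 min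
- the amount of Q then, in percent of the Z charged
- the amount of Q with the amounts as given

- the analysis behind the earlier runs scatters by 0.3 percentage points, standard deviation

- Take the main step alone. Between the last two readings Q gained 0.260 % min⁻¹, and that pace held to the end would give 26.0 %.
- Now add the fading. Between 6.00 min and 10.0 min the gain was 0.850 % min⁻¹, so the pace is dying away. The spacing of the two intervals over the logarithm of their ratio gives the fade time, the time in which the pace of Q falls by a factor e (the lifetime of a pseudo-first-order decay): 3.80 min, as read.
- The pace at the last reading times this fade time is the tail, 0.51 percentage points, so our own figure for Q falls to 17.4 %.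
- Then the rest. X + Q sinks by 0.300 % min⁻¹ as read; that sum does not name the one of the two it leaves, so we make no correction for it and keep our figure as an estimate. With one J charge on hand, we reckon no optimum.
- The forecast gives 16.5 % at the charges as given, and 55 % at 4.5 equiv. On the sinking sum it writes “if it comes from Q, then Q sags”.
- The flask gives 17.4 %, and at best 21.4 % at 2.75 equiv. The forecast's n stands within its margin, but its optimum lies too high by a factor of 1.64 in J and by 34 points in Q.

    G + J ⇌ E + Q (K = 0.702, k = 0.275 M⁻¹ s⁻¹)
    E → D (k = 0.0281 s⁻¹)
    Z + J ⇌ E + X (K = 1.75, k = 0.219 M⁻¹ s⁻¹)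
    X + J ⇌ E + G (K = 1.20, k = 0.0622 M⁻¹ s⁻¹)
    Q + J ⇌ E + L (K = 0.222, k = 0.279 M⁻¹ s⁻¹)

- The 50 min of the flask spans 13.2 fade times, and the flask holds Q at 17.2 % at 25.0 min and at 17.4 % at 50.0 min. The neighbour flask, with [Z] at 140 mM and the same equivalents, starts 4.00 times as concentrated. Counted in this flask's fade time its run is just as long, and we do not scale the fade time by that factor: E → D takes one concentration, the other steps two. That neighbour flask ends with 0 % of its J left, X at 33.4 % against 44.0 % in the flask, and Q at 24.7 % against 17.4 %.

The readings stem from a simulated flask for substances that don't exist, noise included.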